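**Retrosynthetic overview**

1. 14 ⇐ hydrogenolysis of the nona-O-benzyl digallate 13 ⇐ esterification of O3 in 12 ⇐ cis-selective hydride reduction of the (2R)-flavan-3-one 11. Ring A, ring B and both galloyl rings are bought, and ring C is the only ring that is made.
2. O3 is traced back to carbon: 11 ⇐ Baeyer–Villiger exchange of a C3 formyl group for oxygen in the 2H-chromene-3-carbaldehyde 9, which is 7 with O5 galloylated.
3. Ring C ⇐ one catalytic asymmetric domino reaction of the symmetric aldehyde 2 with enal 4: O1–C2 forms by oxa-Michael addition, then the ring closes through the aldol bond C3–C4 with loss of water.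
4. Enabling feature: C4 hangs on C4a of ring A, which lies between the oxygen-bearing carbons C8a (O1) and C5 (O5). As a formyl carbon, C4 is an electrophile flanked by two homotopic hydroxyls, and O1–C2–C3–C4 becomes a β-aryloxy-aldehyde/aldol retron once C3 carries the formyl group that stands in for O3.
5. The hydroxyl not used for O1 remains the only free OH and so marks O5 against the benzylated O7.

Key step: step 3

Remark: flavan numbering (O1, C2, C3, C4, C4a, C5 to C8, C8a; ring B on C2) is used for all bicyclic compounds. Compounds 1, 3, 8 and all reagents are taken as commercial.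

**Step 1**
Reactants: 1 2,4,6-trihydroxybenzaldehyde
Product: 2 4-(benzyloxy)-2,6-dihydroxybenzaldehyde
Conditions: BnBr (1.0 equiv), KHCO3 (1.0 equiv), DMF, rt
Reagents that add atoms: benzyl bromide, BrCc1ccccc1
Why: Williamson etherification, in which the 4-OH is the most acidic hydroxyl and the only one not held in a hydrogen bond to the formyl oxygen, so a weak base and one equivalent of halide should alkylate it alone and keep the mirror symmetry of ring A.

**Step 2**
Reactants: 3 3,4-bis(benzyloxy)benzaldehyde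
Product: 4 (E)-3-[3,4-bis(benzyloxy)phenyl]prop-2-enal
Conditions: Ph3P=CHCHO (1.05 equiv), toluene, 80 °C
Reagents that add atoms: (triphenylphosphoranylidene)acetaldehyde, O=CC=P(c1ccccc1)(c1ccccc1)c1ccccc1
Why: Wittig olefination with a stabilised formyl ylide, which should give the (E)-enal and stop after one homologation as long as the ylide is not used in excess.

**Step 3**
Reactants: 2 4-(benzyloxy)-2,6-dihydroxybenzaldehyde; 4 (E)-3-[3,4-bis(benzyloxy)phenyl]prop-2-enal
Product: 7 (R)-7-(benzyloxy)-2-[3,4-bis(benzyloxy)phenyl]-5-hydroxy-2H-chromene-3-carbaldehyde, via oxa-Michael adduct 5 (not isolated), via aldol adduct 6 (not isolated)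
Conditions: (S)-2-[diphenyl(trimethylsilyloxy)methyl]pyrrolidine (20 mol %), 2-nitrobenzoic acid (20 mol %), 4 Å molecular sieves, toluene, rt, exclusion of light
Reagents that add atoms: none
Why: The amine and enal 4 form an (E)-iminium ion, one of the two homotopic hydroxyls of 2 adds to its β-carbon (O1–C2), the enamine form of 5 attacks with its α-carbon (C3) the formyl carbon next to it (C4), and loss of water from aldol 6 followed by hydrolysis releases 7 and the catalyst. The closest known reaction type is the diarylprolinol silyl ether catalysed domino oxa-Michael/aldol condensation of salicylaldehydes with cinnamaldehydes, which gives 2-aryl-2H-chromene-3-carbaldehydes. Ring C closes through the C3–C4 bond in a 6-(enolexo)-exo-trig aldol mode, and the irreversible dehydration to an enal conjugated with ring A pulls the reversible oxa-Michael step forward. C2, the only stereocentre that persists, is set by the catalyst, whose CPh2(OSiMe3) group covers the Re face of the β-carbon so that O1 arrives on the Si face (2R), while the transient centres C3 and C4 of 6 are erased by the dehydration. The step needs oxygen instead of carbon attack by ring A, no choice between the two hydroxyls, and crossed instead of self-condensation: the formyl group damps the carbon nucleophilicity of C6 and C8, the mirror plane of 2 makes both hydroxyls lead to the same product, and neither aldehyde has an enolisable α-hydrogen before the oxa-Michael step. The unused hydroxyl ends up as the only free OH of 7 and so marks O5 for step 4.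

**Step 4**
Reactants: 7 (R)-7-(benzyloxy)-2-[3,4-bis(benzyloxy)phenyl]-5-hydroxy-2H-chromene-3-carbaldehyde; 8 3,4,5-tris(benzyloxy)benzoic acid
Product: 9 (R)-7-(benzyloxy)-2-[3,4-bis(benzyloxy)phenyl]-3-formyl-2H-chromen-5-yl 3,4,5-tris(benzyloxy)benzoate
Conditions: DCC (1.1 equiv), DMAP (cat.), CH2Cl2, 0 °C to rt
Reagents that add atoms: none
Why: Steglich esterification of the only hydroxyl of 7, giving an ester that belongs to the target and also shields the phenol from the oxidant of step 5, with C2 untouched.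

**Step 5**
Reactants: 9 (R)-7-(benzyloxy)-2-[3,4-bis(benzyloxy)phenyl]-3-formyl-2H-chromen-5-yl 3,4,5-tris(benzyloxy)benzoate
Product: 11 (R)-7-(benzyloxy)-2-[3,4-bis(benzyloxy)phenyl]-3-oxochroman-5-yl 3,4,5-tris(benzyloxy)benzoate, via enol formate 10 (not isolated)
Conditions: 30% aq H2O2 (1.5 equiv), bis(2-nitrophenyl) diselenide (5 mol %), CH2Cl2, rt; then NaHCO3 (cat.), MeOH–THF, 0 °C, short contact
Reagents that add atoms: hydrogen peroxide, OO
Why: Baeyer–Villiger oxidation of an α,β-unsaturated aldehyde to its enol formate, in which the alkenyl carbon C3 (electron-rich through conjugation with ring A) migrates in preference to hydrogen and so exchanges the formyl carbon for O3, followed by transesterification of the very labile enol formate under conditions too weakly basic to enolise C2.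

**Step 6**
Reactants: 11 (R)-7-(benzyloxy)-2-[3,4-bis(benzyloxy)phenyl]-3-oxochroman-5-yl 3,4,5-tris(benzyloxy)benzoate
Product: 12 (2R,3R)-7-(benzyloxy)-2-[3,4-bis(benzyloxy)phenyl]-3-hydroxychroman-5-yl 3,4,5-tris(benzyloxy)benzoate
Conditions: LiBH(s-Bu)3 (1.1 equiv), LiBr, THF, −78 °C; AcOH quench at −78 °C
Reagents that add atoms: none
Why: Diastereoselective ketone reduction with a bulky trialkylborohydride, in which equatorial hydride attack next to the pseudo-equatorial C2 aryl group gives the axial 3-OH and thus the 2,3-cis (2R,3R) relationship, as known for benzylated flavan-3-ones and 2-substituted cyclohexanones; an O5-to-O3 acyl shift in the alkoxide would be harmless because step 7 esterifies whichever hydroxyl is free.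

**Step 7**
Reactants: 12 (2R,3R)-7-(benzyloxy)-2-[3,4-bis(benzyloxy)phenyl]-3-hydroxychroman-5-yl 3,4,5-tris(benzyloxy)benzoate; 8 3,4,5-tris(benzyloxy)benzoic acid
Product: 13 (2R,3R)-7-(benzyloxy)-2-[3,4-bis(benzyloxy)phenyl]chroman-3,5-diyl bis[3,4,5-tris(benzyloxy)benzoate]
Conditions: DCC (1.5 equiv), DMAP (0.5 equiv), CH2Cl2, rt
Reagents that add atoms: none
Why: Steglich esterification of the axial secondary 3-OH, the standard way to 3-O-gallates of flavan-3-ols, which keeps the configuration because the C3–O bond is not touched.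

**Step 8**
Reactants: 13 (2R,3R)-7-(benzyloxy)-2-[3,4-bis(benzyloxy)phenyl]chroman-3,5-diyl bis[3,4,5-tris(benzyloxy)benzoate]
Product: 14 (−)-epicatechin 3,5-di-O-gallate, (2R,3R)
Conditions: H2 (1 atm), Pd(OH)2/C, THF–MeOH, rt
Reagents that add atoms: none
Why: Catalytic hydrogenolysis of all nine benzyl ethers under neutral conditions, which should leave both gallate esters, the cyclic C2–O1 bond and the two stereocentres intact, as is usual for benzylated catechin gallates.

**Compound list**

1 | 2,4,6-trihydroxybenzaldehyde | O=Cc1c(O)cc(O)cc1O | starting material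
2 | 4-(benzyloxy)-2,6-dihydroxybenzaldehyde | O=Cc1c(O)cc(OCc2ccccc2)cc1O | intermediate
3 | 3,4-bis(benzyloxy)benzaldehyde | O=Cc1ccc(OCc2ccccc2)c(OCc2ccccc2)c1 | starting material
4 | (E)-3-[3,4-bis(benzyloxy)phenyl]prop-2-enal | O=C/C=C/c1ccc(OCc2ccccc2)c(OCc2ccccc2)c1 | intermediate
5 | (S)-4-(benzyloxy)-2-{1-[3,4-bis(benzyloxy)phenyl]-3-oxopropoxy}-6-hydroxybenzaldehyde (oxa-Michael adduct, drawn as the free aldehyde; held in the flask as the enamine of the catalyst) | O=CC[C@H](Oc1cc(OCc2ccccc2)cc(O)c1C=O)c1ccc(OCc2ccccc2)c(OCc2ccccc2)c1 | intermediate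
6 | (2S)-7-(benzyloxy)-2-[3,4-bis(benzyloxy)phenyl]-4,5-dihydroxychroman-3-carbaldehyde (aldol adduct, drawn free of catalyst; C3 and C4 not defined, both erased by dehydration) | O=CC1C(O)c2c(O)cc(OCc3ccccc3)cc2O[C@@H]1c1ccc(OCc2ccccc2)c(OCc2ccccc2)c1 | intermediate
7 | (R)-7-(benzyloxy)-2-[3,4-bis(benzyloxy)phenyl]-5-hydroxy-2H-chromene-3-carbaldehyde | O=CC1=Cc2c(O)cc(OCc3ccccc3)cc2O[C@@H]1c1ccc(OCc2ccccc2)c(OCc2ccccc2)c1 | intermediate
8 | 3,4,5-tris(benzyloxy)benzoic acid | O=C(O)c1cc(OCc2ccccc2)c(OCc2ccccc2)c(OCc2ccccc2)c1 | starting material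
9 | (R)-7-(benzyloxy)-2-[3,4-bis(benzyloxy)phenyl]-3-formyl-2H-chromen-5-yl 3,4,5-tris(benzyloxy)benzoate | O=CC1=Cc2c(OC(=O)c3cc(OCc4ccccc4)c(OCc4ccccc4)c(OCc4ccccc4)c3)cc(OCc3ccccc3)cc2O[C@@H]1c1ccc(OCc2ccccc2)c(OCc2ccccc2)c1 | intermediate
10 | (R)-7-(benzyloxy)-2-[3,4-bis(benzyloxy)phenyl]-3-(formyloxy)-2H-chromen-5-yl 3,4,5-tris(benzyloxy)benzoate | O=COC1=Cc2c(OC(=O)c3cc(OCc4ccccc4)c(OCc4ccccc4)c(OCc4ccccc4)c3)cc(OCc3ccccc3)cc2O[C@@H]1c1ccc(OCc2ccccc2)c(OCc2ccccc2)c1 | intermediate
11 | (R)-7-(benzyloxy)-2-[3,4-bis(benzyloxy)phenyl]-3-oxochroman-5-yl 3,4,5-tris(benzyloxy)benzoate | O=C1Cc2c(OC(=O)c3cc(OCc4ccccc4)c(OCc4ccccc4)c(OCc4ccccc4)c3)cc(OCc3ccccc3)cc2O[C@@H]1c1ccc(OCc2ccccc2)c(OCc2ccccc2)c1 | intermediate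
12 | (2R,3R)-7-(benzyloxy)-2-[3,4-bis(benzyloxy)phenyl]-3-hydroxychroman-5-yl 3,4,5-tris(benzyloxy)benzoate | O=C(Oc1cc(OCc3ccccc3)cc2c1C[C@@H](O)[C@@H](c1ccc(OCc3ccccc3)c(OCc3ccccc3)c1)O2)c1cc(OCc2ccccc2)c(OCc2ccccc2)c(OCc2ccccc2)c1 | intermediate
13 | (2R,3R)-7-(benzyloxy)-2-[3,4-bis(benzyloxy)phenyl]chroman-3,5-diyl bis[3,4,5-tris(benzyloxy)benzoate] | O=C(Oc1cc(OCc3ccccc3)cc2c1C[C@@H](OC(=O)c1cc(OCc3ccccc3)c(OCc3ccccc3)c(OCc3ccccc3)c1)[C@@H](c1ccc(OCc3ccccc3)c(OCc3ccccc3)c1)O2)c1cc(OCc2ccccc2)c(OCc2ccccc2)c(OCc2ccccc2)c1 | intermediate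
14 | (−)-epicatechin 3,5-di-O-gallate, (2R,3R) | O=C(Oc1cc(O)cc2c1C[C@@H](OC(=O)c1cc(O)c(O)c(O)c1)[C@@H](c1ccc(O)c(O)c1)O2)c1cc(O)c(O)c(O)c1 | target

**Step count**

Total step count: 8.
Longest linear sequence: 7 steps (1 → 2 → 7 → 9 → 11 → 12 → 13 → 14; the branch 3 → 4 → 7 is equally long).

**Steps most likely to fail**

**Step 3.** The aldol closure onto the hindered, donor-rich formyl group may be slow, and the amine may be tied up reversibly by 2. The oxa-Michael equilibrium would then be passed many times and the enantiomeric purity at C2 would erode. Carbon attack by ring A could also intrude.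

The fallback sets out from 2 and 3 and comes back at 11, bypassing steps 2 to 5.
- Aldehyde 3 is condensed with nitromethane (Henry condensation, NH4OAc, AcOH, heat) to (E)-1,2-bis(benzyloxy)-4-(2-nitrovinyl)benzene F1.
- Compounds 2 and F1 are joined in the known oxa-Michael/Henry/dehydration domino reaction catalysed by a bifunctional thiourea. Here a more nucleophilic nitronate carbon closes ring C and the catalyst binds no aldehyde covalently. The product is (R)-7-(benzyloxy)-2-[3,4-bis(benzyloxy)phenyl]-3-nitro-2H-chromen-5-ol F2.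
- Steglich esterification with 8 gives (R)-7-(benzyloxy)-2-[3,4-bis(benzyloxy)phenyl]-3-nitro-2H-chromen-5-yl 3,4,5-tris(benzyloxy)benzoate F3.
- A reductive Nef-type conversion of the nitroalkene (aqueous TiCl3 buffered with NH4OAc, THF) gives ketone 11.

**Step 5.** Hydrogen may migrate instead of the alkenyl carbon, the electron-rich enol formate may be oxidised further, or configuration at C2 may be lost while the formate is cleaved.

The fallback sets out from 9 and comes back at 11.
- Pinnick oxidation (NaClO2, NaH2PO4, 2-methyl-2-butene) gives (R)-7-(benzyloxy)-2-[3,4-bis(benzyloxy)phenyl]-5-{[3,4,5-tris(benzyloxy)benzoyl]oxy}-2H-chromene-3-carboxylic acid F4.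
- Diphenylphosphoryl azide and Et3N convert it to the acyl azide F5.
- Curtius rearrangement in warm toluene gives the vinyl isocyanate F6.
- tert-Butanol traps it as the tert-butyl enecarbamate F7.
- Mild aqueous acid hydrolysis, the classical entry to chroman-3-ones, gives 11.

**Step 6.** The basic hydride may deprotonate C2 with loss of configuration, may attack the 5-O aryl ester, or may show poor facial selectivity.

The fallback sets out from 10 and comes back at 12, so the configurationally labile ketone is never formed.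
- The enol formate 10 is isolated instead of being cleaved.
- It is hydrogenated over a catalyst that spares benzyl ethers (H2, Pd/C poisoned with ethylenediamine, THF). Hydrogen should add to the C3–C4 double bond on the face away from the C2 aryl group, giving the cis product (2R,3R)-7-(benzyloxy)-2-[3,4-bis(benzyloxy)phenyl]-3-(formyloxy)chroman-5-yl 3,4,5-tris(benzyloxy)benzoate F8.
- Selective methanolysis of the formate (NaHCO3, MeOH, 0 °C) gives 12.

**Further compounds**

F1 | step 3 | (E)-1,2-bis(benzyloxy)-4-(2-nitrovinyl)benzene | O=[N+]([O-])/C=C/c1ccc(OCc2ccccc2)c(OCc2ccccc2)c1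
F2 | step 3 | (R)-7-(benzyloxy)-2-[3,4-bis(benzyloxy)phenyl]-3-nitro-2H-chromen-5-ol | O=[N+]([O-])C1=Cc2c(O)cc(OCc3ccccc3)cc2O[C@@H]1c1ccc(OCc2ccccc2)c(OCc2ccccc2)c1
F3 | step 3 | (R)-7-(benzyloxy)-2-[3,4-bis(benzyloxy)phenyl]-3-nitro-2H-chromen-5-yl 3,4,5-tris(benzyloxy)benzoate | O=[N+]([O-])C1=Cc2c(OC(=O)c3cc(OCc4ccccc4)c(OCc4ccccc4)c(OCc4ccccc4)c3)cc(OCc3ccccc3)cc2O[C@@H]1c1ccc(OCc2ccccc2)c(OCc2ccccc2)c1
F4 | step 5 | (R)-7-(benzyloxy)-2-[3,4-bis(benzyloxy)phenyl]-5-{[3,4,5-tris(benzyloxy)benzoyl]oxy}-2H-chromene-3-carboxylic acid | O=C(O)C1=Cc2c(OC(=O)c3cc(OCc4ccccc4)c(OCc4ccccc4)c(OCc4ccccc4)c3)cc(OCc3ccccc3)cc2O[C@@H]1c1ccc(OCc2ccccc2)c(OCc2ccccc2)c1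
F5 | step 5 | acyl azide of F4, (R) | [N-]=[N+]=NC(=O)C1=Cc2c(OC(=O)c3cc(OCc4ccccc4)c(OCc4ccccc4)c(OCc4ccccc4)c3)cc(OCc3ccccc3)cc2O[C@@H]1c1ccc(OCc2ccccc2)c(OCc2ccccc2)c1
F6 | step 5 | (R)-7-(benzyloxy)-2-[3,4-bis(benzyloxy)phenyl]-3-isocyanato-2H-chromen-5-yl 3,4,5-tris(benzyloxy)benzoate | O=C=NC1=Cc2c(OC(=O)c3cc(OCc4ccccc4)c(OCc4ccccc4)c(OCc4ccccc4)c3)cc(OCc3ccccc3)cc2O[C@@H]1c1ccc(OCc2ccccc2)c(OCc2ccccc2)c1
F7 | step 5 | (R)-7-(benzyloxy)-2-[3,4-bis(benzyloxy)phenyl]-3-[(tert-butoxycarbonyl)amino]-2H-chromen-5-yl 3,4,5-tris(benzyloxy)benzoate | CC(C)(C)OC(=O)NC1=Cc2c(OC(=O)c3cc(OCc4ccccc4)c(OCc4ccccc4)c(OCc4ccccc4)c3)cc(OCc3ccccc3)cc2O[C@@H]1c1ccc(OCc2ccccc2)c(OCc2ccccc2)c1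
F8 | step 6 | (2R,3R)-7-(benzyloxy)-2-[3,4-bis(benzyloxy)phenyl]-3-(formyloxy)chroman-5-yl 3,4,5-tris(benzyloxy)benzoate | O=C(Oc1cc(OCc3ccccc3)cc2c1C[C@@H](OC=O)[C@@H](c1ccc(OCc3ccccc3)c(OCc3ccccc3)c1)O2)c1cc(OCc2ccccc2)c(OCc2ccccc2)c(OCc2ccccc2)c1
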